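The route rests on disconnecting the aryl ether bond O1–C8a of ring C. One copper-catalysed intramolecular O-arylation joins the C2 hydroxyl to C8a and closes the dihydropyranone ring C, with both stereocentres already in place. The feature exploited is that C8a of ring A lies ortho to C4a, the carbon that carries the C4 ketone: a bromide at C8a is activated by that carbonyl, which also holds copper beside it. The precursor is an open-chain (2R,3R) anti-aldol, a 2-benzyloxy-3-hydroxy-3-aryl propanone whose carbonyl bears a 6-bromo-3-methoxy-2,4-bis(methoxymethoxy)phenyl group. It is made from a glycolate anti-aldol Weinreb amide and an ortho-magnesiated symmetric bromoarene.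

Key step: step 12

Assumption: in step 7 the aldehyde–TiCl4 complex is taken to add to the enolate face remote from the 4-benzyl group, so the (S)-auxiliary should give the (2R,3R) anti adduct; if the sense proved opposite, the (R)-auxiliary would be used with nothing else changed.

Remark: the A-ring phenols are carried as pivalates through the borylation–bromination, because that step releases HBr in hot aqueous methanol, which aryl MOM ethers are not expected to survive. The MOM ethers are put on afterwards and are removed at the end under non-protic conditions that spare the C3 acetate.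

Step 1
Reactants: 1 2-methoxyresorcinol (2-methoxybenzene-1,3-diol)
Product: 2 2-methoxy-1,3-phenylene bis(2,2-dimethylpropanoate)
Conditions: PivCl (2.4 equiv), Et3N, DMAP (cat.), CH2Cl2, 0 °C → rt
Reagents that add atoms: pivaloyl chloride, CC(C)(C)C(=O)Cl
Why: DMAP-catalysed O-acylation of both phenols gives a diester that has no C–H bond open to borylation other than ring C5–H, deactivates the ring towards electrophilic bromination and withstands the acidic bromination medium of step 2.

Step 2
Reactants: 2 2-methoxy-1,3-phenylene bis(2,2-dimethylpropanoate)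
Product: 4 5-bromo-2-methoxy-1,3-phenylene bis(2,2-dimethylpropanoate), via arylboronate 3 (not isolated)
Conditions: [Ir(cod)OMe]2 (1.5 mol%), dtbpy (3 mol%), B2pin2 (0.6 equiv), THF, 80 °C; evaporate; CuBr2 (3 equiv), MeOH/H2O 1:1, 80 °C
Reagents that add atoms: copper(II) bromide, Br[Cu]Br; bis(pinacolato)diboron, CC1(C)OB(OC1(C)C)B1OC(C)(C)C(C)(C)O1 (its boryl group appears in 3 only)
Why: Sterically controlled iridium-catalysed C–H borylation can reach only C5, the one ring C–H with no ortho substituent, and copper(II)-mediated bromodeboronation (transmetallation to copper, then C–Br reductive elimination) puts bromine on the same carbon.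

Step 3
Reactants: 4 5-bromo-2-methoxy-1,3-phenylene bis(2,2-dimethylpropanoate)
Product: 5 5-bromo-2-methoxybenzene-1,3-diol
Conditions: K2CO3, MeOH, 40 °C, N2; then 1 M HCl to pH 4
Reagents that add atoms: none
Why: Base-mediated transesterification (methanolysis) of the two aryl esters frees the phenols once the acidic step is past, the aryl bromide and the methyl ether being inert.

Step 4
Reactants: 5 5-bromo-2-methoxybenzene-1,3-diol
Product: 6 5-bromo-2-methoxy-1,3-bis(methoxymethoxy)benzene
Conditions: MOMCl (3 equiv), i-Pr2NEt, CH2Cl2, 0 °C → rt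
Reagents that add atoms: chloromethyl methyl ether, COCCl
Why: O-alkylation of the phenols with the reactive α-chloro ether (Williamson-type) installs two small acetal ethers that later direct ortho-metallation and tolerate base, organomagnesium reagents and hydrogenation.

Step 5
Reactants: 7 4-hydroxybenzaldehyde
Product: 8 4-(methoxymethoxy)benzaldehyde
Conditions: MOMCl, i-Pr2NEt, CH2Cl2, 0 °C → rt
Reagents that add atoms: chloromethyl methyl ether, COCCl
Why: The same Williamson-type O-alkylation masks the phenol, which would otherwise quench the titanium enolate and the arylmagnesium reagent.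

Step 6
Reactants: 9 (4S)-4-benzyl-1,3-oxazolidine-2-thione; 10 benzyloxyacetyl chloride
Product: 11 (4S)-4-benzyl-3-[(benzyloxy)acetyl]-1,3-oxazolidine-2-thione
Conditions: Et3N, CH2Cl2, 0 °C
Reagents that add atoms: none
Why: N-acylation of the oxazolidinethione by the acid chloride under amine base gives the N-glycolyl imide, N-acylation being the thermodynamic outcome over S-acylation.

Step 7
Reactants: 11 (4S)-4-benzyl-3-[(benzyloxy)acetyl]-1,3-oxazolidine-2-thione; 8 4-(methoxymethoxy)benzaldehyde
Product: 13 (4S)-4-benzyl-3-[(2R,3R)-2-(benzyloxy)-3-hydroxy-3-[4-(methoxymethoxy)phenyl]propanoyl]-1,3-oxazolidine-2-thione, via titanium enolate 12 (not isolated)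
Conditions: TiCl4 (1.1 equiv), i-Pr2NEt (1.2 equiv), CH2Cl2, −78 °C; then 8 (2 equiv) premixed with TiCl4 (2.5 equiv), −78 °C; aq. NH4Cl
Reagents that add atoms: titanium tetrachloride, Cl[Ti](Cl)(Cl)Cl (its atoms appear in 12 only; none remain in 13)
Why: In this titanium-mediated anti-selective glycolate aldol addition the chlorotitanium (Z)-enolate adds through an open transition state to the aldehyde activated by a second equivalent of TiCl4, so the α-benzyloxy and β-hydroxy centres (future C3 and C2) should come out anti, and the 4-benzyl group of the (S)-auxiliary shields one enolate face to set both as R, the minor syn isomer being removed by chromatography.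

Step 8
Reactants: 13 (4S)-4-benzyl-3-[(2R,3R)-2-(benzyloxy)-3-hydroxy-3-[4-(methoxymethoxy)phenyl]propanoyl]-1,3-oxazolidine-2-thione
Product: 14 (2R,3R)-2-(benzyloxy)-3-hydroxy-N-methoxy-N-methyl-3-[4-(methoxymethoxy)phenyl]propanamide
Conditions: MeONHMe·HCl (3 equiv), imidazole (5 equiv), CH2Cl2, rt
Reagents that add atoms: N,O-dimethylhydroxylamine hydrochloride, CNOC.Cl
Why: The activated N-acyl oxazolidinethione undergoes direct aminolysis (acyl transfer) by N,O-dimethylhydroxylamine under imidazole buffering, which releases the auxiliary without touching either stereocentre.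

Step 9
Reactants: 14 (2R,3R)-2-(benzyloxy)-3-hydroxy-N-methoxy-N-methyl-3-[4-(methoxymethoxy)phenyl]propanamide
Product: 15 (2R,3R)-2-(benzyloxy)-N-methoxy-N-methyl-3-[4-(methoxymethoxy)phenyl]-3-[(triethylsilyl)oxy]propanamide
Conditions: TESCl, imidazole, DMF, 0 °C → rt
Reagents that add atoms: chlorotriethylsilane, CC[Si](Cl)(CC)CC
Why: Silylation of the secondary benzylic alcohol keeps it from quenching the aryl nucleophile, and the triethylsilyl ether can later be removed by buffered fluoride.

Step 10
Reactants: 6 5-bromo-2-methoxy-1,3-bis(methoxymethoxy)benzene; 15 (2R,3R)-2-(benzyloxy)-N-methoxy-N-methyl-3-[4-(methoxymethoxy)phenyl]-3-[(triethylsilyl)oxy]propanamide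
Product: 17 (2R,3R)-2-(benzyloxy)-1-[6-bromo-3-methoxy-2,4-bis(methoxymethoxy)phenyl]-3-[4-(methoxymethoxy)phenyl]-3-[(triethylsilyl)oxy]propan-1-one, via arylmagnesium chloride 16 (not isolated)
Conditions: 6 (1.6 equiv), TMPMgCl·LiCl (1.5 equiv), THF, 0 °C; then 15 (1.0 equiv), −20 °C → rt; aq. NH4Cl
Reagents that add atoms: 2,2,6,6-tetramethylpiperidinylmagnesium chloride–lithium chloride, CC1(C)CCCC(C)(C)N1[Mg]Cl.[Li+].[Cl-] (magnesium and chlorine appear in 16 only)
Why: Directed ortho-magnesiation with the turbo-Hauser base occurs at the only ring C–H, acidified by the flanking OMOM and bromine, and the arylmagnesium adds once to the amide (Weinreb ketone synthesis through a chelated tetrahedral intermediate helped by the α-benzyloxy group); since 6 is symmetric, only one aryl ketone can form.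

Step 11
Reactants: 17 (2R,3R)-2-(benzyloxy)-1-[6-bromo-3-methoxy-2,4-bis(methoxymethoxy)phenyl]-3-[4-(methoxymethoxy)phenyl]-3-[(triethylsilyl)oxy]propan-1-one
Product: 18 (2R,3R)-2-(benzyloxy)-1-[6-bromo-3-methoxy-2,4-bis(methoxymethoxy)phenyl]-3-hydroxy-3-[4-(methoxymethoxy)phenyl]propan-1-one
Conditions: HF·pyridine, pyridine, THF, 0 °C → rt
Reagents that add atoms: none
Why: Fluoride-mediated desilylation under buffered, slightly acidic conditions should free the benzylic alcohol without retro-aldol cleavage, β-elimination or loss of the MOM ethers.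

Step 12
Reactants: 18 (2R,3R)-2-(benzyloxy)-1-[6-bromo-3-methoxy-2,4-bis(methoxymethoxy)phenyl]-3-hydroxy-3-[4-(methoxymethoxy)phenyl]propan-1-one
Product: 19 (2R,3R)-3-(benzyloxy)-6-methoxy-5,7-bis(methoxymethoxy)-2-[4-(methoxymethoxy)phenyl]-2,3-dihydro-4H-chromen-4-one
Conditions: CuI (10 mol%), 3,4,7,8-tetramethyl-1,10-phenanthroline (20 mol%), Cs2CO3 (1.5 equiv), 4 Å MS, degassed toluene, 80 °C
Reagents that add atoms: none
Why: Carbonate and copper(I) turn the C2 hydroxyl into a phenanthroline-ligated copper(I) alkoxide; with the C4 carbonyl oxygen also bound, copper sits beside C8a, inserts into the C8a–Br bond (oxidative addition to an aryl–copper(III) alkoxide, a seven-membered cupracycle), and reductive elimination forms O1–C8a and returns copper(I). The closest known reaction type is the intramolecular Ullmann-type copper-catalysed O-arylation of aliphatic alcohols that gives chromans, here accelerated by the ortho carbonyl as in Hurtley-type couplings of ortho-halo aryl carbonyl compounds. Ring C closes as a six-membered ring in a 6-exo sense at the sp2 carbon C8a, the C–Br bond being exocyclic to the new ring. No stereocentre is created: the C2–O and C3–O bonds are never broken, so the anti arrangement of 18 should become the 2,3-trans (2R,3R) arrangement of 19. C–O coupling has to outrun retro-aldol cleavage, dehydration and C3 enolisation (which could also open the product to a chalcone); this is addressed by a sparingly soluble carbonate in toluene that keeps free alkoxide low, by the covalent copper alkoxide, by ligand- and ketone-assisted oxidative addition that allows 80 °C or below, and by the benzyl ether at O3, which cannot migrate. Only one hydroxyl and one bromide are present, so no regiochemical choice arises.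

Step 13
Reactants: 19 (2R,3R)-3-(benzyloxy)-6-methoxy-5,7-bis(methoxymethoxy)-2-[4-(methoxymethoxy)phenyl]-2,3-dihydro-4H-chromen-4-one
Product: 20 (2R,3R)-3-hydroxy-6-methoxy-5,7-bis(methoxymethoxy)-2-[4-(methoxymethoxy)phenyl]-2,3-dihydro-4H-chromen-4-one
Conditions: H2 (1 atm), 10% Pd/C, EtOAc, rt
Reagents that add atoms: none
Why: Heterogeneous catalytic hydrogenolysis cleaves the alkyl benzyl ether at O3, while the MOM ethers, the aryl ketone and the ring C2–O1 bond should survive at 1 atm and room temperature, and no aryl bromide is left to be reduced.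

Step 14
Reactants: 20 (2R,3R)-3-hydroxy-6-methoxy-5,7-bis(methoxymethoxy)-2-[4-(methoxymethoxy)phenyl]-2,3-dihydro-4H-chromen-4-one
Product: 21 (2R,3R)-6-methoxy-5,7-bis(methoxymethoxy)-2-[4-(methoxymethoxy)phenyl]-4-oxo-3,4-dihydro-2H-chromen-3-yl acetate
Conditions: Ac2O, pyridine, DMAP (cat.), CH2Cl2, 0 °C
Reagents that add atoms: acetic anhydride, CC(=O)OC(C)=O
Why: DMAP-catalysed O-acylation of the only free hydroxyl, under cold and weakly basic conditions that should neither epimerise C3 nor open ring C.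

Step 15
Reactants: 21 (2R,3R)-6-methoxy-5,7-bis(methoxymethoxy)-2-[4-(methoxymethoxy)phenyl]-4-oxo-3,4-dihydro-2H-chromen-3-yl acetate
Product: 23 (2R,3R)-5,7-dihydroxy-2-(4-hydroxyphenyl)-6-methoxy-4-oxo-3,4-dihydro-2H-chromen-3-yl acetate (6-methoxyaromadendrin 3-O-acetate), via tris-trimethylsilyl ether 22 (not isolated)
Conditions: TMSOTf (8 equiv), 2,2'-bipyridyl (12 equiv), MeCN, 0 °C → rt; then H2O, rt; aq. NaHCO3
Reagents that add atoms: trimethylsilyl trifluoromethanesulfonate, C[Si](C)(C)OS(=O)(=O)C(F)(F)F (its silyl groups appear in 22 only)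
Why: The silyl triflate–bipyridyl complex converts aromatic MOM ethers into aryl silyl ethers (non-protic acetal cleavage, the methoxymethyl unit being captured by bipyridyl and so kept from alkylating C8), and water then hydrolyses these to the phenols, near-neutral conditions that should spare the C3 acetate, the 6-methyl ether and both stereocentres.

Compound list
1 | 2-methoxyresorcinol (2-methoxybenzene-1,3-diol) | COc1c(O)cccc1O | starting material
2 | 2-methoxy-1,3-phenylene bis(2,2-dimethylpropanoate) | COc1c(OC(=O)C(C)(C)C)cccc1OC(=O)C(C)(C)C | intermediate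
3 | 2-methoxy-5-(4,4,5,5-tetramethyl-1,3,2-dioxaborolan-2-yl)-1,3-phenylene bis(2,2-dimethylpropanoate) | COc1c(OC(=O)C(C)(C)C)cc(B2OC(C)(C)C(C)(C)O2)cc1OC(=O)C(C)(C)C | intermediate (not isolated)
4 | 5-bromo-2-methoxy-1,3-phenylene bis(2,2-dimethylpropanoate) | COc1c(OC(=O)C(C)(C)C)cc(Br)cc1OC(=O)C(C)(C)C | intermediate
5 | 5-bromo-2-methoxybenzene-1,3-diol | COc1c(O)cc(Br)cc1O | intermediate
6 | 5-bromo-2-methoxy-1,3-bis(methoxymethoxy)benzene | COCOc1cc(Br)cc(OCOC)c1OC | intermediate
7 | 4-hydroxybenzaldehyde | O=Cc1ccc(O)cc1 | starting material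
8 | 4-(methoxymethoxy)benzaldehyde | COCOc1ccc(C=O)cc1 | intermediate
9 | (4S)-4-benzyl-1,3-oxazolidine-2-thione | S=C1N[C@@H](Cc2ccccc2)CO1 | starting material
10 | benzyloxyacetyl chloride | O=C(Cl)COCc1ccccc1 | starting material
11 | (4S)-4-benzyl-3-[(benzyloxy)acetyl]-1,3-oxazolidine-2-thione | S=C1OC[C@H](Cc2ccccc2)N1C(=O)COCc1ccccc1 | intermediate
12 | trichlorotitanium (Z)-enolate of 11 | Cl[Ti](Cl)(Cl)O/C(=C\OCc1ccccc1)N1C(=S)OC[C@@H]1Cc1ccccc1 | intermediate (not isolated)
13 | (4S)-4-benzyl-3-[(2R,3R)-2-(benzyloxy)-3-hydroxy-3-[4-(methoxymethoxy)phenyl]propanoyl]-1,3-oxazolidine-2-thione | S=C1OC[C@H](Cc2ccccc2)N1C(=O)[C@H](OCc1ccccc1)[C@@H](c1ccc(OCOC)cc1)O | intermediate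
14 | (2R,3R)-2-(benzyloxy)-3-hydroxy-N-methoxy-N-methyl-3-[4-(methoxymethoxy)phenyl]propanamide | CON(C)C(=O)[C@H](OCc1ccccc1)[C@@H](c1ccc(OCOC)cc1)O | intermediate
15 | (2R,3R)-2-(benzyloxy)-N-methoxy-N-methyl-3-[4-(methoxymethoxy)phenyl]-3-[(triethylsilyl)oxy]propanamide | CON(C)C(=O)[C@H](OCc1ccccc1)[C@@H](c1ccc(OCOC)cc1)O[Si](CC)(CC)CC | intermediate
16 | [6-bromo-3-methoxy-2,4-bis(methoxymethoxy)phenyl]magnesium chloride (lithium chloride complex) | COc1c(OCOC)cc(Br)c([Mg]Cl)c1OCOC | intermediate (not isolated)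
17 | (2R,3R)-2-(benzyloxy)-1-[6-bromo-3-methoxy-2,4-bis(methoxymethoxy)phenyl]-3-[4-(methoxymethoxy)phenyl]-3-[(triethylsilyl)oxy]propan-1-one | COc1c(OCOC)cc(Br)c(c1OCOC)C(=O)[C@H](OCc1ccccc1)[C@@H](c1ccc(OCOC)cc1)O[Si](CC)(CC)CC | intermediate
18 | (2R,3R)-2-(benzyloxy)-1-[6-bromo-3-methoxy-2,4-bis(methoxymethoxy)phenyl]-3-hydroxy-3-[4-(methoxymethoxy)phenyl]propan-1-one (anti-aldol bromoketone) | COc1c(OCOC)cc(Br)c(c1OCOC)C(=O)[C@H](OCc1ccccc1)[C@@H](c1ccc(OCOC)cc1)O | intermediate
19 | (2R,3R)-3-(benzyloxy)-6-methoxy-5,7-bis(methoxymethoxy)-2-[4-(methoxymethoxy)phenyl]-2,3-dihydro-4H-chromen-4-one (trans-3-O-benzyl-5,7,4'-tris-O-methoxymethyl-6-methoxyaromadendrin) | COc1c(OCOC)cc2c(c1OCOC)C(=O)[C@H](OCc3ccccc3)[C@@H](c3ccc(OCOC)cc3)O2 | intermediate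
20 | (2R,3R)-3-hydroxy-6-methoxy-5,7-bis(methoxymethoxy)-2-[4-(methoxymethoxy)phenyl]-2,3-dihydro-4H-chromen-4-one | COc1c(OCOC)cc2c(c1OCOC)C(=O)[C@H](O)[C@@H](c3ccc(OCOC)cc3)O2 | intermediate
21 | (2R,3R)-6-methoxy-5,7-bis(methoxymethoxy)-2-[4-(methoxymethoxy)phenyl]-4-oxo-3,4-dihydro-2H-chromen-3-yl acetate | COc1c(OCOC)cc2c(c1OCOC)C(=O)[C@H](OC(C)=O)[C@@H](c3ccc(OCOC)cc3)O2 | intermediate
22 | (2R,3R)-6-methoxy-4-oxo-5,7-bis[(trimethylsilyl)oxy]-2-{4-[(trimethylsilyl)oxy]phenyl}-3,4-dihydro-2H-chromen-3-yl acetate | COc1c(O[Si](C)(C)C)cc2c(c1O[Si](C)(C)C)C(=O)[C@H](OC(C)=O)[C@@H](c3ccc(O[Si](C)(C)C)cc3)O2 | intermediate (not isolated)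
23 | (2R,3R)-5,7-dihydroxy-2-(4-hydroxyphenyl)-6-methoxy-4-oxo-3,4-dihydro-2H-chromen-3-yl acetate (6-methoxyaromadendrin 3-O-acetate) | COc1c(O)cc2c(c1O)C(=O)[C@H](OC(C)=O)[C@@H](c1ccc(O)cc1)O2 | target

Total step count: 15. Longest linear sequence: 10 steps (1 → 2 → 4 → 5 → 6 → 17 → 18 → 19 → 20 → 21 → 23; the branch from 7 through 8, 13, 14 and 15 is equally long).

Steps most likely to fail

Step 12. Base-induced retro-aldol fragmentation or dehydration of the β-hydroxy ketone, or enolisation at C3 followed by opening of the product, may outpace C–O bond formation. The fallback sets out from 18 and removes the aldol carbonyl before the ring closure. Reduction with NaBH4 (MeOH/THF, 0 °C) should give (1RS,2R,3R)-2-(benzyloxy)-1-[6-bromo-3-methoxy-2,4-bis(methoxymethoxy)phenyl]-3-[4-(methoxymethoxy)phenyl]propane-1,3-diol F1, which is stable to carbonate. The same copper-catalysed O-arylation (CuI, tetramethylphenanthroline, Cs2CO3, toluene, 110 °C) can then only engage the C3 hydroxyl, since the C1 hydroxyl would have to form a four-membered ring. This should give 2,3-trans-3-(benzyloxy)-6-methoxy-5,7-bis(methoxymethoxy)-2-[4-(methoxymethoxy)phenyl]chroman-4-ol F2 as a mixture of C4 epimers. Dess–Martin oxidation (NaHCO3-buffered, CH2Cl2) of the C4 carbinol returns to 19.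

Step 10. Slow addition of the doubly ortho-substituted arylmagnesium to the amide, with competing deprotonation next to the amide carbonyl and decay of the ortho-bromoaryl metal on warming, may leave the ketone unformed. The fallback sets out from 15 and uses a more electrophilic acceptor. DIBAL-H (THF, −78 °C) should reduce the Weinreb amide to (2R,3R)-2-(benzyloxy)-3-[4-(methoxymethoxy)phenyl]-3-[(triethylsilyl)oxy]propanal F3. Addition of 16 at −40 → 0 °C should give 2-(benzyloxy)-1-[6-bromo-3-methoxy-2,4-bis(methoxymethoxy)phenyl]-3-[4-(methoxymethoxy)phenyl]-3-[(triethylsilyl)oxy]propan-1-ol F4, with C2 and C3 as in 17 and both C1 epimers acceptable. Dess–Martin oxidation then returns to 17.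

Step 7. Weak anti over syn selectivity with the electron-rich aromatic aldehyde, an unexpected sense of facial induction, or loss of the MOM ether to excess TiCl4 may erode the supply of 13. The fallback sets out from 10 and 8, avoids any strong Lewis acid and returns at 14. (4S)-4-Benzyl-1,3-oxazolidin-2-one is acylated with 10 (n-BuLi, THF, −78 °C) to (4S)-4-benzyl-3-[(benzyloxy)acetyl]-1,3-oxazolidin-2-one F5. The magnesium chloride-catalysed Evans anti-aldol with 8 (MgCl2 10 mol%, Et3N, TMSCl, EtOAc, rt) proceeds through a chelated magnesium (Z)-enolate attacked on the face remote from the benzyl group, so the (S)-imide is expected to give the anti adduct as its silyl ether, (4S)-4-benzyl-3-[(2R,3R)-2-(benzyloxy)-3-[4-(methoxymethoxy)phenyl]-3-[(trimethylsilyl)oxy]propanoyl]-1,3-oxazolidin-2-one F6. Brief dilute HCl in THF should cleave it to (4S)-4-benzyl-3-[(2R,3R)-2-(benzyloxy)-3-hydroxy-3-[4-(methoxymethoxy)phenyl]propanoyl]-1,3-oxazolidin-2-one F7. Transamination with Me3Al and MeONHMe·HCl (CH2Cl2, 0 °C) then gives 14.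

Further compounds
F1 | step 12 | (1RS,2R,3R)-2-(benzyloxy)-1-[6-bromo-3-methoxy-2,4-bis(methoxymethoxy)phenyl]-3-[4-(methoxymethoxy)phenyl]propane-1,3-diol | COc1c(OCOC)cc(Br)c(c1OCOC)C(O)[C@H](OCc1ccccc1)[C@@H](c1ccc(OCOC)cc1)O
F2 | step 12 | (2R,3S,4RS)-3-(benzyloxy)-6-methoxy-5,7-bis(methoxymethoxy)-2-[4-(methoxymethoxy)phenyl]-3,4-dihydro-2H-chromen-4-ol (2,3-trans) | COc1c(OCOC)cc2c(c1OCOC)C(O)[C@H](OCc3ccccc3)[C@@H](c3ccc(OCOC)cc3)O2
F3 | step 10 | (2R,3R)-2-(benzyloxy)-3-[4-(methoxymethoxy)phenyl]-3-[(triethylsilyl)oxy]propanal | O=C[C@H](OCc1ccccc1)[C@@H](c1ccc(OCOC)cc1)O[Si](CC)(CC)CC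
F4 | step 10 | (1RS,2S,3R)-2-(benzyloxy)-1-[6-bromo-3-methoxy-2,4-bis(methoxymethoxy)phenyl]-3-[4-(methoxymethoxy)phenyl]-3-[(triethylsilyl)oxy]propan-1-ol | COc1c(OCOC)cc(Br)c(c1OCOC)C(O)[C@H](OCc1ccccc1)[C@@H](c1ccc(OCOC)cc1)O[Si](CC)(CC)CC
F5 | step 7 | (4S)-4-benzyl-3-[(benzyloxy)acetyl]-1,3-oxazolidin-2-one | O=C1OC[C@H](Cc2ccccc2)N1C(=O)COCc1ccccc1
F6 | step 7 | (4S)-4-benzyl-3-[(2R,3R)-2-(benzyloxy)-3-[4-(methoxymethoxy)phenyl]-3-[(trimethylsilyl)oxy]propanoyl]-1,3-oxazolidin-2-one | O=C1OC[C@H](Cc2ccccc2)N1C(=O)[C@H](OCc1ccccc1)[C@@H](c1ccc(OCOC)cc1)O[Si](C)(C)C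
F7 | step 7 | (4S)-4-benzyl-3-[(2R,3R)-2-(benzyloxy)-3-hydroxy-3-[4-(methoxymethoxy)phenyl]propanoyl]-1,3-oxazolidin-2-one | O=C1OC[C@H](Cc2ccccc2)N1C(=O)[C@H](OCc1ccccc1)[C@@H](c1ccc(OCOC)cc1)O
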